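What the north-east run leaves at 6.5 min is a question about one difference: it repeats the west charges of 0.0800 M starting material and 0.00240 M free catalyst, but also holds 0.0240 M of product.

| flask | starting material | free catalyst | product | time |
|---|---|---|---|---|
| west | 0.0800 M | 0.00240 M |  |  |
| south-west | 0.0800 M | 0.00120 M |  |  |
| east | 0.160 M | 0.00240 M |  |  |
| north-east | 0.0800 M | 0.00240 M | 0.0240 M | 6.5 min |

- west run (time / min: [starting material] / M): 0.26: 0.07788; 0.58: 0.07516; 1.3: 0.06992; 2.9: 0.05973; 6.5: 0.04387
- south-west run (time / min: [starting material] / M): 0.26: 0.07862; 0.58: 0.07663; 1.3: 0.07280; 2.9: 0.06511; 6.5: 0.05152
- east run (time / min: [starting material] / M): 0.26: 0.15475; 0.58: 0.14897; 1.3: 0.13689; 2.9: 0.11473; 6.5: 0.08189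

(standard deviation of a reading: 2 × 10⁻⁴ M)

- how the opening rate goes with [starting material] round the charge of the west run: the exponent of the rate at two percent of starting material gone to product (one fixed amount of product, the same in the runs compared)
- how the opening rate goes with [free catalyst] round the charge of the west run: the exponent of the rate at two percent of starting material gone to product
- starting material in the north-east run at 6.5 min, as a share of the starting material charged

- Overall: starting material -> product, with free catalyst as catalyst.
- Constant volume, constant temperature.
- What is held in complexes is read along with the free species.
- An order is taken over about fifteen percent of the charge, up and down.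

The west run has 0.0924 min⁻¹ as its mean pseudo-first-order constant k, the natural logarithm of charge over remainder divided by the time. Its fraction left, f = exp(−kt), is 54.8%, and a relative error in k moves f by that error times f ln(1/f), a factor of 0.329.

Now each input in turn. The north-east charges repeat those of the west run, so an error in either order does not enter this reckoning. One reading's scatter is 0.250% of the charge, which is small. The number still to be read is how far k falls per molar of material turned over, here called the drag.

The east run gives it. Over the first 1.3 min, k reads 0.104 min⁻¹ in the west run and 0.120 min⁻¹ in the east run. Between 2.9 min and 6.5 min the east run reads 0.0937 min⁻¹ at a mean [starting material] of 0.0983 M, where a straight line through the opening values expects 0.109 min⁻¹. Dividing that relative fall by the starting material gone gives a drag of 2.26 M⁻¹. Counting the added product as that much turnover, this reckoning gives the north-east run k = 0.0874 min⁻¹ and a remainder of 56.7%, a shift of 1.9 percentage points from the west remainder, larger than the scatter of one reading.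

The forecast, made separately, gives orders of 1.25 in starting material and 0.5 in free catalyst and a north-east remainder of 56.5%, against the 56.7% reckoned here, reading the drift in part as “mild product inhibition”.

The flask gives orders of 1.0 in starting material and 0.60 in free catalyst and leaves 57.0% in the north-east run.

    2 free catalyst ⇌ catalyst dimer, settled at all times (1350 M⁻¹)
    free catalyst + starting material → product + free catalyst (109.2 M⁻¹ min⁻¹)
    2 starting material → homo dimer (0.1302 M⁻¹ min⁻¹)
    free catalyst + product ⇌ catalyst-product complex, settled at all times (24.60 M⁻¹)

That remainder puts k in the north-east run at 0.0865 min⁻¹, lower than the west value of 0.0924 min⁻¹. The slowing comes from the pairing of free catalyst with product to catalyst-product complex. The north-east run without that pairing leaves 52.2%, so its mean k is 0.0999 min⁻¹, higher than the west value, and the pairing lowers the mean k of the north-east run by 13.4%.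

(All runs were computed on assumed constants; the scatter is artificial.)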